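North-west and north charge reagent nearly level with substrate, 1.1 equiv in each, so let the two fall together at rate k·s·s, with k the rate constant, s the substrate present, c the substrate charged and t the time.

| flask | substrate | reagent | temperature | remark | time |
|---|---|---|---|---|---|
| north-west | 0.092 M | 1.1 equiv | 55 °C | run made earlier |  |
| north | 0.15 M | 1.1 equiv | 75 °C | run made earlier |  |
| teal | 0.066 M | 1.10 equiv | 70 °C |  | 20 min |
| red | 0.066 M | 1.10 equiv | 80 °C |  | 20 min |

| run | time / min | single product / % | substrate / % |
|---|---|---|---|
| north-west | 3.00 | 3.0 | 91.5 |
| north-west | 6.00 | 6.6 | 84.1 |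
| north-west | 12.0 | 12.3 | 72.7 |
| north-west | 20.0 | 16.0 | 62.6 |
| north-west | 40.0 | 20.7 | 42.6 |
| north | 1.50 | 8.1 | 76.9 |
| north | 3.00 | 12.8 | 62.6 |
| north | 6.00 | 17.3 | 44.4 |
| north | 10.0 | 16.2 | 31.9 |
| north | 20.0 | 13.4 | 16.9 |

(scatter of a reading: 0.5 percentage points)

* which of the two there is more of at the end, teal (bis adduct / single product)
* which of the two there is more of at the end, red (bis adduct / single product)
* single product at the end, in percent of the substrate charged, teal
* single product at the end, in percent of the substrate charged, red

Integrate that rate:

substrate left = 1/(1 + Da), with Da = k·c·t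

Take each run at the reading nearest the conversion expected here: Da is 1.35 in north-west and 1.25 in north. Their k differ by a factor 3.80; spread ln k evenly over temperature:

teal: Da = 1.32, substrate left 43.1%

red: Da = 2.56, substrate left 28.1%

Read Da, the Damköhler number, as time counted in first half-lives of substrate.

Now test it. North at 6.00 min and north-west at 40.0 min hold 44.4% and 42.6% of substrate, yet single product reads 17.3% and 20.7%, so Da doesn't give the split. Watch the gap: north-west's first reading lacks 5.5 percentage points, more than its 3.0% of single product, so substrate has a second way out. Let φ be single product per substrate lost, as read; its highest reading in north-west, at 12.0 min, is 0.451. Count φ of the lost substrate as single product plus bis adduct, and take single product from the runs: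

teal: 25.6% minus 18.1% leaves bis adduct 7.50%

red: 32.4% minus 16.2% leaves bis adduct 16.2%

So expect more single product than bis adduct in teal, and a near tie in red.

The forecast gives bis adduct in teal and bis adduct in red, with single product 18% and 15.5%, holding “so most goes to bis adduct from the start”. On teal we differ.

Teal gives single product as the answer, 17.7% against 10.8% of bis adduct.

Red gives bis adduct as the answer, 20.5% against 15.4% of single product.

    substrate + reagent → single product (k = 0.360 M⁻¹ min⁻¹, Ea = 58.0 kJ mol⁻¹)
    substrate + reagent → other mono adduct (k = 0.0300 M⁻¹ min⁻¹, Ea = 62.0 kJ mol⁻¹)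
    reagent + single product → bis adduct (k = 0.730 M⁻¹ min⁻¹, Ea = 71.0 kJ mol⁻¹)
    reagent + other mono adduct → bis adduct (k = 0.640 M⁻¹ min⁻¹, Ea = 74.0 kJ mol⁻¹)
    2 substrate → self-condensation product (k = 0.230 M⁻¹ min⁻¹, Ea = 72.0 kJ mol⁻¹)
    (constants at 70 °C)

Now take a neighbour of teal with 0.660 equiv of reagent, the rest as in teal, and scale the φ part of Da with the reagent:

Da = 1.08, substrate left 48.1%

That neighbour ends with 50.0% of substrate, 13.6% of single product and 4.58% of bis adduct.

(The earlier runs and the new flask were computed on assumed constants, noise included.)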